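**Strategy**

Ring numbering: C1 is the ring carbonyl, C2=C3 the alkene, C5 the carbinol carbon. Everything rests on forming C1–C2 and C5–C6 together: the ring is read as an opened 7-oxanorbornadiene in which the C5 hydroxyl is the old furan oxygen and C6–C1(=O) an old 3-bromopropiolate. The key step is an intramolecular furan Diels–Alder reaction of the bromopropiolate ester of a 1-(2-furyl)alkan-2-ol; it makes both bonds and the quaternary C5 at once, steered by the (S)-carbinol through a temporary δ-lactone. It exploits the two β-hydroxy ketone arrays around C5: the lactone carbon later leaves as CO2, SmI2 cuts the bridge at C2, and the carbinol becomes the side-chain ketone.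

Key step: step 5

Remark: 3-bromopropiolic acid is prepared in step 1 because its commercial supply is uncertain. The facial sense drawn for step 5 assumes that the forming lactone lies on the side of the oxygen bridge, as is usual for tethered furan cycloadditions.

**Route**

Step 1
Reactants: 1 propiolic acid
Product: 2 3-bromopropiolic acid
Conditions: KOH, Br2, H2O, 0 °C; then H2SO4 (aq)
Reagents that add atoms: bromine, BrBr
Why: Hypobromite formed from Br2 and KOH should brominate the terminal alkyne carbon of potassium propiolate (electrophilic halogenation of an acetylide), and acidification frees the bromo acid.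

Step 2
Reactants: 3 methyl linoleate; 4 2-(furan-2-yl)acetic acid
Product: 6 (10Z,13Z)-1-(furan-2-yl)nonadeca-10,13-dien-2-one, via β-keto acid 5 (not isolated)
Conditions: LiN(SiMe3)2 (3.3 equiv), THF, −20 °C to rt; then 2 M HCl, 40 °C
Reagents that add atoms: none
Why: Dianion Claisen condensation: the enediolate of 4 should be C-acylated by ester 3, and the β-keto acid 5 freed on acidification loses CO2 to the ketone, the amide base being too weak to touch the bis-allylic CH2 groups or the furan ring.

Step 3
Reactants: 6 (10Z,13Z)-1-(furan-2-yl)nonadeca-10,13-dien-2-one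
Product: 7 (2S,10Z,13Z)-1-(furan-2-yl)nonadeca-10,13-dien-2-ol
Conditions: (S)-selective ketoreductase, NADP+ (cat.), 2-propanol, phosphate buffer pH 7 with DMSO, 30 °C
Reagents that add atoms: none
Why: Biocatalytic asymmetric ketone reduction: a ketoreductase, chosen from a panel for (S)-selectivity, should transfer hydride from NADPH to one carbonyl face and so set the carbinol centre, telling the furylmethyl arm from the long alkyl arm, a CH2-versus-CH2 choice that oxazaborolidine or transfer-hydrogenation catalysts do not make.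

Step 4
Reactants: 7 (2S,10Z,13Z)-1-(furan-2-yl)nonadeca-10,13-dien-2-ol; 2 3-bromopropiolic acid
Product: 8 (2S,10Z,13Z)-1-(furan-2-yl)nonadeca-10,13-dien-2-yl 3-bromoprop-2-ynoate
Conditions: DCC, DMAP (5 mol %), CH2Cl2, −20 °C to 0 °C
Reagents that add atoms: none
Why: Steglich esterification at low temperature with little DMAP should acylate the carbinol with retention and without conjugate addition to the bromoalkynoate.

Step 5
Reactants: 8 (2S,10Z,13Z)-1-(furan-2-yl)nonadeca-10,13-dien-2-yl 3-bromoprop-2-ynoate
Product: 9 bromo oxanorbornadiene δ-lactone (3-bromo-7-oxabicyclo[2.2.1]hepta-2,5-diene whose C2 carboxyl is lactonised onto the (S)-carbinol of the chain on bridgehead C1)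
Conditions: toluene (0.01 M), BHT (cat.), 85 °C, dark
Reagents that add atoms: none
Why: A thermal, concerted but asynchronous [4+2] cycloaddition joins the furan diene to the bromoalkynoate, the unsubstituted furan α-carbon bonding to the bromine-bearing alkyne carbon and the substituted furan α-carbon to the ester-bearing one, which is the polarity that untethered 2-alkylfurans show with 3-bromopropiolates and which the four-atom ester tether enforces. The closest known reactions are the intermolecular furan/3-bromopropiolate Diels–Alder reaction and the intramolecular furan cycloadditions of unsaturated esters and sulfonates of 1-(2-furyl)alkan-2-ols. The cyclohexadiene ring of the oxanorbornadiene is closed by the [4+2] event itself, and the δ-lactone is closed in the fused mode, the two tether-bearing termini bonding to each other. Both bridgeheads, and with them the quaternary carbon that keeps the oxygen, are created together, and their sense is set by the (S)-carbinol, because the forming lactone should lie on the side of the oxygen bridge with the C17 chain pseudo-equatorial. Only facial selectivity is needed, since an alkyne has no endo/exo issue, and a minor bridgehead epimer would be a separable diastereomer that can revert to 8 on heating.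

Step 6
Reactants: 9 bromo oxanorbornadiene δ-lactone
Product: 11 3,3-dimethoxy-1-[(2S,10Z,13Z)-2-hydroxynonadeca-10,13-dien-1-yl]-7-oxabicyclo[2.2.1]hept-5-ene-2-carboxylic acid, via dimethyl ketal lactone 10 (not isolated)
Conditions: NaOMe (3 equiv), MeOH, 0 °C to rt; then H2O, 40 °C; then 1 M HCl to pH 4, 0 °C
Reagents that add atoms: sodium methoxide, C[O-].[Na+]; water, O
Why: Addition–elimination then conjugate addition of methoxide at the bromine-bearing carbon (the known route from 3-bromo-7-oxanorbornadiene-2-carboxylates to their 3,3-dimethoxy derivatives) should give ketal 10, whose δ-lactone is then opened by hydroxide (saponification); the ketal keeps the ester α-carbon from becoming a stabilised enolate that could expel the bridge oxygen, a cyclic ketal with the freed carbinol is out of geometric reach, and the new CH(CO2H) centre forms as a mixture that step 8 erases.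

Step 7
Reactants: 11 3,3-dimethoxy-1-[(2S,10Z,13Z)-2-hydroxynonadeca-10,13-dien-1-yl]-7-oxabicyclo[2.2.1]hept-5-ene-2-carboxylic acid
Product: 12 3,3-dimethoxy-1-[(10Z,13Z)-2-oxononadeca-10,13-dien-1-yl]-7-oxabicyclo[2.2.1]hept-5-ene-2-carboxylic acid
Conditions: Dess–Martin periodinane, NaHCO3, CH2Cl2, 0 °C to rt (crude 11 used at once)
Reagents that add atoms: none
Why: Dess–Martin oxidation under bicarbonate buffer should convert the only oxidisable alcohol into the side-chain ketone at once after step 6, which removes the hydroxyl that could otherwise re-close the lactone and leaves the alkenes and the ketal untouched.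

Step 8
Reactants: 12 3,3-dimethoxy-1-[(10Z,13Z)-2-oxononadeca-10,13-dien-1-yl]-7-oxabicyclo[2.2.1]hept-5-ene-2-carboxylic acid
Product: 14 (1S,4S)-4-[(10Z,13Z)-2-oxononadeca-10,13-dien-1-yl]-7-oxabicyclo[2.2.1]hept-5-en-2-one, via β-keto acid 13 (not isolated)
Conditions: 2 M HCl, THF, 35 °C
Reagents that add atoms: water, O
Why: Acid-catalysed ketal hydrolysis unmasks the ring ketone, and the β-keto acid 13 should lose CO2 through its enol (decarboxylation of a β-keto acid) under conditions that give neither ketone an enolate able to eject the bridge oxygen.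

Step 9
Reactants: 14 (1S,4S)-4-[(10Z,13Z)-2-oxononadeca-10,13-dien-1-yl]-7-oxabicyclo[2.2.1]hept-5-en-2-one
Product: 16 (S)-5-hydroxy-5-[(10Z,13Z)-2-oxononadeca-10,13-dien-1-yl]cyclohex-2-en-1-one (target), via β,γ-enone 15 (not isolated)
Conditions: SmI2 (2.2 equiv), THF/MeOH, −78 °C; then Et3N (cat.), CH2Cl2, 0 °C
Reagents that add atoms: none
Why: Ketyl formation by SmI2 at the strained α-alkoxy ketone should break the C–O bond between the bridge oxygen and the bridgehead next to the carbonyl (the known reductive opening of 7-oxabicyclo[2.2.1]heptan-2-ones), leaving the oxygen on the quaternary carbon as the tertiary alcohol with unchanged configuration; the dienolate is protonated to β,γ-enone 15, which a trace of Et3N moves into conjugation, while the isolated ketone and the skipped diene are inert at −78 °C.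

**Compound list**

1 | propiolic acid | C#CC(=O)O | starting material
2 | 3-bromopropiolic acid | BrC#CC(=O)O | intermediate
3 | methyl linoleate (methyl (9Z,12Z)-octadeca-9,12-dienoate) | CCCCC/C=C\C/C=C\CCCCCCCC(=O)OC | starting material
4 | 2-(furan-2-yl)acetic acid | OC(=O)Cc1ccco1 | starting material
5 | (11Z,14Z)-2-(furan-2-yl)-3-oxoicosa-11,14-dienoic acid (racemic at C2, not isolated) | CCCCC/C=C\C/C=C\CCCCCCCC(=O)C(C(=O)O)c1ccco1 | intermediate
6 | (10Z,13Z)-1-(furan-2-yl)nonadeca-10,13-dien-2-one | CCCCC/C=C\C/C=C\CCCCCCCC(=O)Cc1ccco1 | intermediate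
7 | (2S,10Z,13Z)-1-(furan-2-yl)nonadeca-10,13-dien-2-ol | CCCCC/C=C\C/C=C\CCCCCCC[C@H](O)Cc1ccco1 | intermediate
8 | (2S,10Z,13Z)-1-(furan-2-yl)nonadeca-10,13-dien-2-yl 3-bromoprop-2-ynoate | BrC#CC(=O)O[C@@H](CCCCCCC/C=C\C/C=C\CCCCC)Cc1ccco1 | intermediate
9 | bromo oxanorbornadiene δ-lactone (chain carbinol carbon S; bridgeheads in the sense that leads to (1S,4S)-14) | BrC1=C2C(=O)O[C@@H](CCCCCCC/C=C\C/C=C\CCCCC)C[C@]23O[C@H]1C=C3 | intermediate
10 | dimethyl ketal lactone (3,3-dimethoxy analogue of 9 with CH at the lactone α-carbon, epimers there; not isolated) | COC1(OC)C2C(=O)O[C@@H](CCCCCCC/C=C\C/C=C\CCCCC)C[C@]23O[C@H]1C=C3 | intermediate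
11 | 3,3-dimethoxy-1-[(2S,10Z,13Z)-2-hydroxynonadeca-10,13-dien-1-yl]-7-oxabicyclo[2.2.1]hept-5-ene-2-carboxylic acid (C2 epimers; bridgeheads as in 14) | COC1(OC)C(C(=O)O)[C@]2(C[C@@H](O)CCCCCCC/C=C\C/C=C\CCCCC)O[C@H]1C=C2 | intermediate
12 | 3,3-dimethoxy-1-[(10Z,13Z)-2-oxononadeca-10,13-dien-1-yl]-7-oxabicyclo[2.2.1]hept-5-ene-2-carboxylic acid (C2 epimers; bridgeheads as in 14) | COC1(OC)C(C(=O)O)[C@]2(CC(=O)CCCCCCC/C=C\C/C=C\CCCCC)O[C@H]1C=C2 | intermediate
13 | 3-oxo-1-[(10Z,13Z)-2-oxononadeca-10,13-dien-1-yl]-7-oxabicyclo[2.2.1]hept-5-ene-2-carboxylic acid (not isolated) | O=C1C(C(=O)O)[C@]2(CC(=O)CCCCCCC/C=C\C/C=C\CCCCC)O[C@H]1C=C2 | intermediate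
14 | (1S,4S)-4-[(10Z,13Z)-2-oxononadeca-10,13-dien-1-yl]-7-oxabicyclo[2.2.1]hept-5-en-2-one | O=C1C[C@]2(CC(=O)CCCCCCC/C=C\C/C=C\CCCCC)O[C@H]1C=C2 | intermediate
15 | (S)-5-hydroxy-5-[(10Z,13Z)-2-oxononadeca-10,13-dien-1-yl]cyclohex-3-en-1-one (not isolated) | CCCCC/C=C\C/C=C\CCCCCCCC(=O)C[C@@]1(O)C=CCC(=O)C1 | intermediate
16 | (S)-5-hydroxy-5-[(10Z,13Z)-2-oxononadeca-10,13-dien-1-yl]cyclohex-2-en-1-one | CCCCC/C=C\C/C=C\CCCCCCCC(=O)C[C@@]1(O)CC=CC(=O)C1 | target

**Count and risks**

Total steps: 9. Longest linear sequence: 8 steps (steps 2 to 9, from methyl linoleate and 2-(furan-2-yl)acetic acid); step 1 is a one-step side branch.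

Step 5. The cyclisation may be slow, because the ester has to leave its preferred s-trans form before the alkyne can reach the furan, so that intermolecular addition or decay of the bromoalkynoate could compete. The remote carbinol may also discriminate the two furan faces only weakly. Fallback, from 7 back to 9: the two C–C bonds are made between separate partners and the lactone is closed afterwards. Alcohol 7 is heated (benzene, 80 °C) with methyl 3-bromoprop-2-ynoate F1 (from methyl propiolate, NBS, AgNO3 cat., acetone). This should give the hydroxy ester adduct F2 with the same regiochemistry as both bridgehead diastereomers. The diastereomer with the bridgehead sense of 9 is separated by chromatography, and Ti(OiPr)4 (cat.) in toluene at 80 °C closes its δ-lactone by transesterification to give 9.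

Step 6. The ester enolate may expel the bridge oxygen under methoxide or hydroxide, the crowded lactone may hydrolyse slowly, and the hydroxy acid may re-close to the lactone on acidification. Fallback, from 7 back to 14: the tether is given up so that no lactone has to be hydrolysed.
- Alcohol 7 is silylated (t-BuPh2SiCl, imidazole, DMF) to the silyl ether F3.
- F3 is heated with tert-butyl 3-bromoprop-2-ynoate F4 (from tert-butyl propiolate, NBS, AgNO3 cat.) to give the adduct F5 as both bridgehead diastereomers; the one with the bridgehead sense of 14 is taken on after chromatography.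
- NaOMe in MeOH gives the dimethyl ketal tert-butyl ester F6.
- CF3CO2H in wet CH2Cl2 removes the tert-butyl group by acidolysis at the alkyl–oxygen bond (indifferent to crowding at the carbonyl), hydrolyses the ketal and lets the β-keto acid lose CO2, giving the silyl-protected ketone F7.
- HF·pyridine in THF gives the hydroxy ketone F8, and Dess–Martin oxidation returns to 14.

Step 3. The very lipophilic ketone may be converted poorly in the aqueous medium, and the enzyme may not distinguish the two methylene-flanked faces well enough. Fallback, from 3 back to 7: the carbinol centre is taken from a resolved epoxide instead.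
- Ester 3 is reduced with i-Bu2AlH (toluene, −78 °C) to (9Z,12Z)-octadeca-9,12-dienal F9.
- Corey–Chaykovsky methylenation (Me3SI, NaH, DMSO) gives the racemic oxirane F10.
- Hydrolytic kinetic resolution with (S,S)-(salen)Co(OAc), a complex of trivalent cobalt, and 0.55 equiv H2O should hydrolyse the (R)-oxirane and leave the (S)-oxirane F11.
- 2-Furyllithium (furan, n-BuLi, THF, 0 °C to rt) opens F11 at its CH2 terminus with retention at the carbinol carbon to give 7.

**Further compounds**

F1 | step 5 | methyl 3-bromoprop-2-ynoate | BrC#CC(=O)OC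
F2 | step 5 | methyl 3-bromo-1-[(2S,10Z,13Z)-2-hydroxynonadeca-10,13-dien-1-yl]-7-oxabicyclo[2.2.1]hepta-2,5-diene-2-carboxylate (both bridgehead diastereomers) | BrC1=C(C(=O)OC)C2(C[C@@H](O)CCCCCCC/C=C\C/C=C\CCCCC)OC1C=C2
F3 | step 6 | tert-butyl{[(2S,10Z,13Z)-1-(furan-2-yl)nonadeca-10,13-dien-2-yl]oxy}diphenylsilane | CCCCC/C=C\C/C=C\CCCCCCC[C@H](O[Si](c1ccccc1)(c1ccccc1)C(C)(C)C)Cc1ccco1
F4 | step 6 | tert-butyl 3-bromoprop-2-ynoate | BrC#CC(=O)OC(C)(C)C
F5 | step 6 | tert-butyl 3-bromo-1-[(2S,10Z,13Z)-2-(tert-butyldiphenylsilyloxy)nonadeca-10,13-dien-1-yl]-7-oxabicyclo[2.2.1]hepta-2,5-diene-2-carboxylate (both bridgehead diastereomers) | BrC1=C(C(=O)OC(C)(C)C)C2(C[C@@H](O[Si](c3ccccc3)(c3ccccc3)C(C)(C)C)CCCCCCC/C=C\C/C=C\CCCCC)OC1C=C2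
F6 | step 6 | tert-butyl 3,3-dimethoxy-1-[(2S,10Z,13Z)-2-(tert-butyldiphenylsilyloxy)nonadeca-10,13-dien-1-yl]-7-oxabicyclo[2.2.1]hept-5-ene-2-carboxylate (bridgeheads as in 14, C2 epimers) | COC1(OC)C(C(=O)OC(C)(C)C)[C@]2(C[C@@H](O[Si](c3ccccc3)(c3ccccc3)C(C)(C)C)CCCCCCC/C=C\C/C=C\CCCCC)O[C@H]1C=C2
F7 | step 6 | (1S,4S)-4-[(2S,10Z,13Z)-2-(tert-butyldiphenylsilyloxy)nonadeca-10,13-dien-1-yl]-7-oxabicyclo[2.2.1]hept-5-en-2-one | O=C1C[C@]2(C[C@@H](O[Si](c3ccccc3)(c3ccccc3)C(C)(C)C)CCCCCCC/C=C\C/C=C\CCCCC)O[C@H]1C=C2
F8 | step 6 | (1S,4S)-4-[(2S,10Z,13Z)-2-hydroxynonadeca-10,13-dien-1-yl]-7-oxabicyclo[2.2.1]hept-5-en-2-one | O=C1C[C@]2(C[C@@H](O)CCCCCCC/C=C\C/C=C\CCCCC)O[C@H]1C=C2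
F9 | step 3 | (9Z,12Z)-octadeca-9,12-dienal | CCCCC/C=C\C/C=C\CCCCCCCC=O
F10 | step 3 | racemic 2-[(8Z,11Z)-heptadeca-8,11-dien-1-yl]oxirane | CCCCC/C=C\C/C=C\CCCCCCCC1CO1
F11 | step 3 | (S)-2-[(8Z,11Z)-heptadeca-8,11-dien-1-yl]oxirane | CCCCC/C=C\C/C=C\CCCCCCC[C@H]1CO1
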